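Numbering of the bicyclo[2.2.2]octane core: C1 methyl-bearing bridgehead, C2 ketone and C3 carbinol of the ketol bridge, C4 CH bridgehead, C5 sorbyl-bearing carbon, C6 ring ketone, C7 spiro carbon, C8 CH2. Last disconnections: global desilylation, then the C5–C4 and C5–C6 bonds, so that C5 with the whole sorbyl ketone is excised as (3E,5E)-1-diazohepta-3,5-dien-2-one and a bicyclo[2.2.1]heptane-2,7-dione remains in which C6 bridges C1 and C4.
Enabling feature: C5 is the central carbon of a β-diketone (ring ketone C6 plus exocyclic sorbyl ketone), the retron of a diazoketone–ketone homologation. C6 lies between the quaternary, α-keto bridgehead C1 (poor migrating group) and the CH bridgehead C4, and a 7-norbornanone carbonyl is strained. Insertion of C5 into C6–C4 therefore turns the five-membered ring C1–C6–C4–C8–C7 into the six-membered ring C1–C6–C5–C4–C8–C7.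
Norbornanedione from ozonolysis of a 7-isopropylidene group; ketol bridge from exo-face MeMgBr addition to the C2/C3 dione, itself from OsO4 dihydroxylation and Swern oxidation of a norbornene.
Norbornene from an exo-selective Diels–Alder reaction of 1-methyl-6,6-dimethylfulvene with O-TBS-scytolide (forms C1–C7 and C4–C8, sets C1, C4 and C7).
Scytolide from (−)-shikimic acid by Mitsunobu inversion of the allylic carbinol, carbenoid O–H insertion, Horner–Wadsworth–Emmons methylenation and lactonization. Order of ring formation: cyclohexene (chiral pool), 1,4-dioxan-2-one, bicyclo[2.2.1]heptene, then ring expansion to the bicyclo[2.2.2]octane.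

Key step: step 18

Remark: the 2-acyl-1,3-diketone unit is treated as the hydrogen-bonded Z-enol drawn in the target SMILES, so C5 needs no stereocontrol. The core atom labels C1–C8 are also used for the norbornane intermediates (C5 absent); the cyclohexene positions are called C-3, C-4, C-5 as in shikimic acid.

Step 1
Reactants: 1 (−)-shikimic acid
Product: 2 methyl shikimate 4,5-butane-2,3-diacetal (trans-fused 2,3-dimethoxy-2,3-dimethyl-1,4-dioxane on O-4/O-5, both methoxy groups axial; free 3-OH cis to O-4)
Conditions: butane-2,3-dione, HC(OMe)3, MeOH, camphorsulfonic acid (cat.), reflux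
Reagents that add atoms: butane-2,3-dione CC(=O)C(C)=O; methanol CO; trimethyl orthoformate COC(OC)OC
Why: Fischer esterification and butane-2,3-diacetal formation proceed in one pot; the diacetal selects the trans-diequatorial 4,5-diol (methoxy groups axial by the anomeric effect) and leaves the allylic 3-OH free.

Step 2
Reactants: 2 methyl shikimate 4,5-butane-2,3-diacetal
Product: 3 4-nitrobenzoate of methyl 3-epi-shikimate 4,5-butane-2,3-diacetal (ester oxygen trans to O-4)
Conditions: 4-nitrobenzoic acid, PPh3, diisopropyl azodicarboxylate, THF, 0 °C → rt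
Reagents that add atoms: 4-nitrobenzoic acid O=C(O)c1ccc(cc1)[N+](=O)[O-]
Why: Mitsunobu esterification inverts the only free carbinol by SN2 displacement of its oxyphosphonium salt, which sets the trans relationship of O-3 and O-4 that the trans-fused dioxanone needs.

Step 3
Reactants: 3 the 3-epi 4-nitrobenzoate
Product: 4 methyl 3-epi-shikimate 4,5-butane-2,3-diacetal (free 3-OH trans to O-4)
Conditions: K2CO3 (cat.), MeOH, 0 °C
Reagents that add atoms: none
Why: Base-catalysed transesterification with methanol removes the activated aryl ester, while the methyl ester exchanges degenerately and the diacetal is inert to base.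

Step 4
Reactants: 5 trimethyl phosphonoacetate
Product: 6 methyl diazo(dimethoxyphosphoryl)acetate
Conditions: 4-acetamidobenzenesulfonyl azide, 1,8-diazabicyclo[5.4.0]undec-7-ene, MeCN, 0 °C → rt
Reagents that add atoms: 4-acetamidobenzenesulfonyl azide CC(=O)Nc1ccc(cc1)S(=O)(=O)N=[N+]=[N-]
Why: Regitz diazo transfer from the sulfonyl azide to the doubly activated methylene group gives the acceptor-substituted diazo compound.

Step 5
Reactants: 4 methyl 3-epi-shikimate 4,5-butane-2,3-diacetal; 6 methyl diazo(dimethoxyphosphoryl)acetate
Product: 7 methyl 2-(dimethoxyphosphoryl)-2-alkoxyacetate in which the alkoxy oxygen is O-3 of 4 (both epimers at the phosphonate carbon)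
Conditions: Rh2(OAc)4 (1 mol%), PhH, 80 °C
Reagents that add atoms: none
Why: Rhodium-carbenoid O–H insertion (oxonium ylide formation and proton transfer) forms the ether bond with retention at the carbinol carbon, and the electron-poor ring alkene is not cyclopropanated.

Step 6
Reactants: 7 the phosphonoacetate ether
Product: 8 enol pyruvate ether (methyl 2-alkoxyacrylate on O-3 of the diacetal)
Conditions: LiN(SiMe3)2, THF, −78 °C; then CH2O (gas), −78 → 0 °C
Reagents that add atoms: formaldehyde C=O
Why: Horner–Wadsworth–Emmons olefination of the α-alkoxy phosphonate anion with formaldehyde gives the 2-alkoxyacrylate without touching any stereocentre.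

Step 7
Reactants: 8 the enol pyruvate ether
Product: 10 scytolide (trans-fused 3-methylene-1,4-dioxan-2-one on O-3/O-4; free 5-OH), via enol-pyruvate diol 9 (not isolated)
Conditions: CF3CO2H/H2O (9:1), rt; evaporate; camphorsulfonic acid (cat.), PhMe, 80 °C
Reagents that add atoms: none
Why: Aqueous acid hydrolyses the diacetal, and acid-catalysed transesterification by the 4-OH then closes the lactone (6-exo-trig acyl substitution), trans-fused because O-3 and O-4 are trans, while the 5-OH could only give a seven-membered ring.

Step 8
Reactants: 10 scytolide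
Product: 11 O-tert-butyldimethylsilyl scytolide
Conditions: t-BuMe2SiCl, imidazole, DMF, rt
Reagents that add atoms: tert-butyldimethylsilyl chloride CC(C)(C)[Si](C)(C)Cl
Why: Standard silylation of the remaining secondary alcohol protects it against the later Swern oxidation and the Grignard and diazo reagents.

Step 9
Reactants: 12 2-methylcyclopent-2-en-1-one
Product: 13 2-methyl-1-(prop-1-en-2-yl)cyclopent-2-en-1-ol (racemic)
Conditions: isopropenylmagnesium bromide, CeCl3, THF, −78 °C
Reagents that add atoms: isopropenylmagnesium bromide C=C(C)[Mg]Br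
Why: Cerium-mediated 1,2-addition of the Grignard reagent to the enone carbonyl suppresses enolisation and conjugate addition; the carbinol stereocentre is destroyed in the next step.

Step 10
Reactants: 13 the tertiary dienol
Product: 15 1-methyl-6,6-dimethylfulvene, via isopropenyl diene 14 (not isolated)
Conditions: p-TsOH·H2O (cat.), 4 Å molecular sieves, CH2Cl2, 0 °C; then KOt-Bu (cat.), THF, 0 °C
Reagents that add atoms: none
Why: E1 dehydration of the doubly allylic tertiary alcohol gives the isopropenylcyclopentadiene, and base-mediated prototropy through the cyclopentadienide converts it into the cross-conjugated fulvene, whose exocyclic carbon is fixed next to the methyl-bearing ring carbon by the constitution of 12.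

Step 11
Reactants: 11 O-tert-butyldimethylsilyl scytolide; 15 1-methyl-6,6-dimethylfulvene
Product: 16 norbornene adduct (C1 methyl bridgehead, C2=C3 alkene, C4–H bridgehead, C6 isopropylidene bridge, spiro C7 with ether oxygen endo and lactone carbonyl exo, C8 methylene)
Conditions: 15 (4 equiv), 2,6-di-tert-butyl-4-methylphenol (cat.), CH2Cl2, 12 kbar, 25 °C
Reagents that add atoms: none
Why: Intermolecular Diels–Alder reaction of the fulvene ring diene with the captodative α-methylene lactone: the methylene terminus (C8) bonds to the unsubstituted diene terminus (C4) and the oxygenated carbon (C7) to the methyl-bearing terminus (C1) (ortho rule for a 1-alkyl diene in an asynchronous transition state), the s-cis-locked lactone carbonyl takes the exo position as is usual for α-methylene lactones, and addition to the alkene face that makes the new C1–C7 bond axial on the dioxanone chair (cis to H-3 of the cyclohexene) gives the required configuration of C1, C4 and C7 relative to the shikimate stereocentres; this facial preference is the least secure element, and the diastereomers are to be separated at this stage.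

Step 12
Reactants: 16 the norbornene adduct
Product: 17 exo,exo-C2,C3-diol
Conditions: OsO4 (2 mol%), N-methylmorpholine N-oxide, acetone/H2O, 0 °C
Reagents that add atoms: N-methylmorpholine N-oxide C[N+]1([O-])CCOCC1; water O
Why: Catalytic osmylation (syn-dihydroxylation) attacks the strained norbornene double bond on its exo face much faster than the hindered tetrasubstituted alkylidene or the electron-poor cyclohexenecarboxylate; the diol configuration is erased in the next step.

Step 13
Reactants: 17 the exo,exo-diol
Product: 18 C2,C3-dione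
Conditions: (COCl)2, Me2SO, CH2Cl2, −78 °C; then Et3N, −78 → 0 °C
Reagents that add atoms: none
Why: Double Swern oxidation of the cis-diol gives the non-enolisable α-diketone without C–C cleavage.

Step 14
Reactants: 18 the C2,C3-dione
Product: 19 tertiary α-ketol (C2 ketone; C3 with methyl exo and hydroxyl endo)
Conditions: MeMgBr (1.05 equiv), THF, −78 °C
Reagents that add atoms: methylmagnesium bromide C[Mg]Br
Why: Grignard 1,2-addition to the less hindered C3 carbonyl (C2 is shielded by the quaternary C1) from the exo face, syn to the flat C6 alkylidene bridge and anti to the endo substituents on C7 and C8, places methyl exo and hydroxyl endo and so sets C3; at −78 °C the α-diketone should react far faster than the lactone and the ester.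

Step 15
Reactants: 19 the α-ketol
Product: 20 C3 triethylsilyl ether
Conditions: Et3SiOSO2CF3, 2,6-lutidine, CH2Cl2, 0 °C
Reagents that add atoms: triethylsilyl trifluoromethanesulfonate CC[Si](CC)(CC)OS(=O)(=O)C(F)(F)F
Why: Silyl triflate silylation of the tertiary hydroxyl blocks α-ketol rearrangement and O–H insertion under the later Lewis-acidic diazo conditions; the C2 ketone has no α-hydrogen and cannot form a silyl enol ether.

Step 16
Reactants: 20 the triethylsilyl ether
Product: 21 bicyclo[2.2.1]heptane-2,7-dione (C6 bridging ketone unmasked)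
Conditions: O3 (1 equiv), CH2Cl2/pyridine, −78 °C; then Me2S
Reagents that add atoms: ozone [O-][O+]=O
Why: Ozonolysis with reductive work-up cleaves the electron-rich tetrasubstituted exocyclic alkene selectively in the presence of the deactivated cyclohexenecarboxylate; the strained, non-enolisable β-diketone is used at once and kept away from nucleophiles.

Step 17
Reactants: 22 sorbyl chloride [(2E,4E)-hexa-2,4-dienoyl chloride]
Product: 23 (3E,5E)-1-diazohepta-3,5-dien-2-one
Conditions: Me3SiCHN2, MeCN/THF, 0 °C
Reagents that add atoms: (trimethylsilyl)diazomethane C[Si](C)(C)C=[N+]=[N-]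
Why: Acylation of the diazoalkane by the acid chloride (Arndt–Eistert-type diazoketone synthesis) with chloride-induced desilylation gives the diazomethyl ketone; the silylated reagent avoids dipolar cycloaddition to the dienoyl system.

Step 18
Reactants: 21 the bicyclo[2.2.1]heptane-2,7-dione; 23 the sorbyl diazomethyl ketone
Product: 25 bis-silyl ether of the target, via diazonium alkoxide 24 (not isolated)
Conditions: Sc(OTf)3 (10 mol%), CH2Cl2, −40 → 0 °C
Reagents that add atoms: none
Why: The Lewis acid activates the strained bridging C6 carbonyl, the nucleophilic diazo carbon of 23 adds to it to give the diazonium alkoxide 24, and a 1,2-shift of the C6–C4 bond to the diazonium carbon with loss of N2 inserts that carbon as C5 between C6 and C4, giving the 2-acyl ketone that tautomerises to the hydrogen-bonded enol. The closest known reaction type is the Lewis-acid-promoted homologation (Tiffeneau–Demjanov-type ring expansion) of cyclic ketones with α-diazo carbonyl compounds such as ethyl diazoacetate, and diazomethyl ketones are known partners in the analogous homologation of aldehydes to 1,3-diketones. No ring is closed: the five-membered rings C1–C6–C4–C8–C7 and C1–C2–C3–C4–C6 are each enlarged by one carbon, so the bicyclo[2.2.1]heptane becomes the bicyclo[2.2.2]octane, driven by release of the 7-norbornanone strain. C4 migrates with retention and C1, C3 and C7 are untouched; C5 is the only new sp3 centre and is erased by enolisation. The step needs chemoselectivity for C6 over the C2 ketone, secured by the strain at C6 and by the two fully substituted neighbours of C2, and migration of C4 rather than C1, secured because C1 is quaternary and α to the C2 carbonyl (an electron-poor, poor migrating group) while the C5–N2 bond can rotate freely to align with C6–C4. Retro-Claisen cleavage of the non-enolisable β-diketone is avoided by the absence of base and nucleophiles, and the whole sorbyl side chain arrives in the same operation.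

Step 19
Reactants: 25 the bis-silyl ether
Product: 26 target CNP0259039.2
Conditions: HF·pyridine, pyridine, THF, 0 °C → rt
Reagents that add atoms: none
Why: Fluoride-mediated cleavage of both silyl ethers under buffered, non-basic conditions should leave the lactone, the ester and the acidic enolised triketone intact.

Compound list
1 | (−)-shikimic acid | O[C@@H]1C=C(C(=O)O)C[C@@H](O)[C@@H]1O | starting material
2 | methyl shikimate 4,5-butane-2,3-diacetal (methoxy groups axial, 3-OH cis to O-4) | COC(=O)C1=C[C@@H](O)[C@H]2O[C@](C)(OC)[C@@](C)(OC)O[C@@H]2C1 | intermediate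
3 | 4-nitrobenzoate of methyl 3-epi-shikimate 4,5-butane-2,3-diacetal | COC(=O)C1=C[C@H](OC(=O)c3ccc(cc3)[N+](=O)[O-])[C@H]2O[C@](C)(OC)[C@@](C)(OC)O[C@@H]2C1 | intermediate
4 | methyl 3-epi-shikimate 4,5-butane-2,3-diacetal | COC(=O)C1=C[C@H](O)[C@H]2O[C@](C)(OC)[C@@](C)(OC)O[C@@H]2C1 | intermediate
5 | trimethyl phosphonoacetate | COC(=O)CP(=O)(OC)OC | starting material
6 | methyl diazo(dimethoxyphosphoryl)acetate | COC(=O)C(=[N+]=[N-])P(=O)(OC)OC | intermediate
7 | O-3 ether of 4 with methyl 2-(dimethoxyphosphoryl)acetate (epimers at the phosphonate carbon) | COC(=O)C1=C[C@H](OC(C(=O)OC)P(=O)(OC)OC)[C@H]2O[C@](C)(OC)[C@@](C)(OC)O[C@@H]2C1 | intermediate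
8 | enol pyruvate ether (methyl 2-alkoxyacrylate on O-3) of the diacetal | COC(=O)C1=C[C@H](OC(=C)C(=O)OC)[C@H]2O[C@](C)(OC)[C@@](C)(OC)O[C@@H]2C1 | intermediate
9 | enol pyruvate ether 4,5-diol | COC(=O)C1=C[C@H](OC(=C)C(=O)OC)[C@@H](O)[C@H](O)C1 | intermediate
10 | scytolide | C=C1O[C@H]2C=C(C(=O)OC)C[C@@H](O)[C@@H]2OC1=O | intermediate
11 | O-tert-butyldimethylsilyl scytolide | C=C1O[C@H]2C=C(C(=O)OC)C[C@@H](O[Si](C)(C)C(C)(C)C)[C@@H]2OC1=O | intermediate
12 | 2-methylcyclopent-2-en-1-one | CC1=CCCC1=O | starting material
13 | 2-methyl-1-(prop-1-en-2-yl)cyclopent-2-en-1-ol (racemic) | CC1=CCCC1(O)C(C)=C | intermediate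
14 | 3-methyl-2-(prop-1-en-2-yl)cyclopenta-1,3-diene | CC1=CCC=C1C(C)=C | intermediate
15 | 1-methyl-6,6-dimethylfulvene [1-methyl-5-(propan-2-ylidene)cyclopenta-1,3-diene] | CC1=CC=CC1=C(C)C | intermediate
16 | Diels–Alder adduct: 7-isopropylidene norbornene, C1 methyl, spiro C7 with ether O endo and lactone C=O exo | CC(C)=C1[C@@]2(C)C=C[C@@H]1C[C@]21O[C@H]3C=C(C(=O)OC)C[C@@H](O[Si](C)(C)C(C)(C)C)[C@@H]3OC1=O | intermediate
17 | exo,exo-C2,C3-diol of 16 | CC(C)=C1[C@@]2(C)[C@@H](O)[C@@H](O)[C@@H]1C[C@]21O[C@H]3C=C(C(=O)OC)C[C@@H](O[Si](C)(C)C(C)(C)C)[C@@H]3OC1=O | intermediate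
18 | C2,C3-dione | CC(C)=C1[C@@]2(C)C(=O)C(=O)[C@@H]1C[C@]21O[C@H]3C=C(C(=O)OC)C[C@@H](O[Si](C)(C)C(C)(C)C)[C@@H]3OC1=O | intermediate
19 | α-ketol: C2 ketone, C3 methyl exo and hydroxyl endo | CC(C)=C1[C@@]2(C)C(=O)[C@](C)(O)[C@@H]1C[C@]21O[C@H]3C=C(C(=O)OC)C[C@@H](O[Si](C)(C)C(C)(C)C)[C@@H]3OC1=O | intermediate
20 | C3 triethylsilyl ether of 19 | CC(C)=C1[C@@]2(C)C(=O)[C@](C)(O[Si](CC)(CC)CC)[C@@H]1C[C@]21O[C@H]3C=C(C(=O)OC)C[C@@H](O[Si](C)(C)C(C)(C)C)[C@@H]3OC1=O | intermediate
21 | bicyclo[2.2.1]heptane-2,7-dione (C2 and bridging C6 ketones) | O=C1[C@@]2(C)C(=O)[C@](C)(O[Si](CC)(CC)CC)[C@@H]1C[C@]21O[C@H]3C=C(C(=O)OC)C[C@@H](O[Si](C)(C)C(C)(C)C)[C@@H]3OC1=O | intermediate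
22 | sorbyl chloride, (2E,4E)-hexa-2,4-dienoyl chloride | C/C=C/C=C/C(Cl)=O | starting material
23 | (3E,5E)-1-diazohepta-3,5-dien-2-one | C/C=C/C=C/C(=O)C=[N+]=[N-] | intermediate
24 | diazonium alkoxide at C6 (scandium-bound in the flask; both configurations at C5 and C6) | C/C=C/C=C/C(=O)C([N+]#N)C1([O-])[C@@]2(C)C(=O)[C@](C)(O[Si](CC)(CC)CC)[C@@H]1C[C@]21O[C@H]3C=C(C(=O)OC)C[C@@H](O[Si](C)(C)C(C)(C)C)[C@@H]3OC1=O | intermediate
25 | target with C3–O–SiEt3 and cyclohexene 5-O–SiMe2t-Bu | C/C=C/C=C/C(O)=C1/C(=O)[C@@]2(C)C(=O)[C@](C)(O[Si](CC)(CC)CC)[C@@H]1C[C@]21O[C@H]3C=C(C(=O)OC)C[C@@H](O[Si](C)(C)C(C)(C)C)[C@@H]3OC1=O | intermediate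
26 | CNP0259039.2 | C/C=C/C=C/C(O)=C1/C(=O)[C@@]2(C)C(=O)[C@](C)(O)[C@@H]1C[C@]21O[C@H]2C=C(C(=O)OC)C[C@@H](O)[C@@H]2OC1=O | target

Total step count: 19. Longest linear sequence: 15 steps (steps 1, 2, 3, 5, 6, 7, 8, 11, 12, 13, 14, 15, 16, 18, 19).

Steps most likely to fail

Step 18. The acyl-stabilised dienyl diazoketone is a weak nucleophile, so its addition to the congested bridging carbonyl may be slower than Lewis-acid-induced decomposition of the diazoketone or ring-opening of the strained diketone by adventitious nucleophiles. The fallback separates ring expansion from acylation. Starting from 21, ring expansion with the far more nucleophilic diazomethane (CH2N2, Et2O, 0 °C; the classical uncatalysed homologation of strained ketones, with the same migratory preference for C4) should give the C5-unsubstituted bicyclo[2.2.2]octane-2,6-dione F1. Soft enolisation of its only enolisable position, C5, with MgBr2·OEt2 and i-Pr2NEt in CH2Cl2 and C-acylation with sorbyl chloride 22 should then give 25, where the route is rejoined.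

Step 11. Bond formation between the methyl-bearing diene terminus and the fully substituted dienophile carbon may be slow, leading to cycloreversion, erosion of the regiochemistry and poor exo and π-facial discrimination. The fallback uses a diene whose regiochemistry is enforced electronically and which should react at low temperature; it does not by itself remove the π-facial uncertainty.
- 3-Methylcyclopent-2-en-1-one F2 is silylated (t-BuMe2SiOSO2CF3, Et3N, CH2Cl2) to the silyl dienol ether F3.
- Vinylogous Mukaiyama alkylation at the γ-carbon of F3 with 2,2-dimethoxypropane (Me3SiOSO2CF3 cat., CH2Cl2, −78 °C) gives the methoxy ketone F4.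
- E1cB loss of methanol (1,8-diazabicyclo[5.4.0]undec-7-ene, CH2Cl2) gives the dienone 3-methyl-4-(propan-2-ylidene)cyclopent-2-en-1-one F5.
- Silylation of its cross-conjugated enolate (LiN(SiMe3)2, t-BuMe2SiCl, THF, −78 °C) gives the 3-siloxyfulvene F6.
- Diels–Alder reaction of F6 with 11 (PhMe, rt) gives the silyl enol ether adduct F7; the siloxy group directs the methylene terminus to the unsubstituted diene terminus.
- OsO4/N-methylmorpholine N-oxide converts the enol ether into the acyloin F8, and Swern oxidation of F8 gives the dione 18, where the route is rejoined.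

Step 14. The Grignard reagent may attack the activated spiro-lactone or add twice, and discrimination between the two ketone carbonyls may be incomplete. The fallback introduces the methyl group as an electrophile. Starting from diol 17, selective silylation of the less hindered C3 hydroxyl (Et3SiCl, imidazole, DMF, 0 °C; the C2 hydroxyl is neopentylic) gives the mono-silyl ether F9. Swern oxidation gives the α-silyloxy ketone F10. Deprotonation at C3, the only enolisable position (LiN(SiMe3)2, THF, −78 °C), and exo-face methylation with MeI should give 20 directly, where the route is rejoined.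

Further compounds
F1 | step 18 | C5-unsubstituted bicyclo[2.2.2]octane-2,6-dione (25 without the sorbyl group) | C1C(=O)[C@@]2(C)C(=O)[C@](C)(O[Si](CC)(CC)CC)[C@@H]1C[C@]21O[C@H]3C=C(C(=O)OC)C[C@@H](O[Si](C)(C)C(C)(C)C)[C@@H]3OC1=O
F2 | step 11 | 3-methylcyclopent-2-en-1-one | CC1=CC(=O)CC1
F3 | step 11 | tert-butyldimethyl[(3-methylcyclopenta-1,3-dien-1-yl)oxy]silane | CC1=CCC(O[Si](C)(C)C(C)(C)C)=C1
F4 | step 11 | 4-(2-methoxypropan-2-yl)-3-methylcyclopent-2-en-1-one (racemic) | CC1=CC(=O)CC1C(C)(C)OC
F5 | step 11 | 3-methyl-4-(propan-2-ylidene)cyclopent-2-en-1-one | CC1=CC(=O)CC1=C(C)C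
F6 | step 11 | 3-(tert-butyldimethylsilyloxy)-1-methyl-6,6-dimethylfulvene | CC1=CC(O[Si](C)(C)C(C)(C)C)=CC1=C(C)C
F7 | step 11 | Diels–Alder adduct with C3 silyl enol ether | CC(C)=C1[C@@]2(C)C=C(O[Si](C)(C)C(C)(C)C)[C@@H]1C[C@]21O[C@H]3C=C(C(=O)OC)C[C@@H](O[Si](C)(C)C(C)(C)C)[C@@H]3OC1=O
F8 | step 11 | acyloin: C3 ketone, C2 exo-hydroxyl | CC(C)=C1[C@@]2(C)[C@@H](O)C(=O)[C@@H]1C[C@]21O[C@H]3C=C(C(=O)OC)C[C@@H](O[Si](C)(C)C(C)(C)C)[C@@H]3OC1=O
F9 | step 14 | C3 mono-triethylsilyl ether of diol 17 | CC(C)=C1[C@@]2(C)[C@@H](O)[C@@H](O[Si](CC)(CC)CC)[C@@H]1C[C@]21O[C@H]3C=C(C(=O)OC)C[C@@H](O[Si](C)(C)C(C)(C)C)[C@@H]3OC1=O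
F10 | step 14 | C2 ketone with C3 exo-triethylsilyloxy group | CC(C)=C1[C@@]2(C)C(=O)[C@@H](O[Si](CC)(CC)CC)[C@@H]1C[C@]21O[C@H]3C=C(C(=O)OC)C[C@@H](O[Si](C)(C)C(C)(C)C)[C@@H]3OC1=O
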